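**Retrosynthetic overview**

1. Ring numbering: C1 is the ring CH that carries the 6-methylhepta-1,5-dien-2-yl group (C15=C16H2), then C2H2, C3=C4(Me) (Z), C5, C6, C7=C8(Me) (Z), C9, C10, C11=C12(Me) (E), C13H2, C14 (CH–OMe). Last disconnection: the O–CH3 bond, giving the macrocyclic C14 alcohol.
2. Key disconnection: ring bond C12–C13, giving an acyclic precursor with a monosubstituted (R)-epoxide (C13–C14) and a methyl-capped alkyne (CH3–C12≡C11). A nickel-catalysed reductive alkyne–epoxide macrocyclisation forms the 14-membered ring, the E C11=C12 alkene and the C14 hydroxyl in one operation. The enabling feature is the homoallylic array C14(O)–C13H2–C12(CH3)=C11H inside the 14-membered ring, which is the retron of a cis hydroalkylation of a 2-alkyne by the CH2 end of a terminal epoxide.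
3. Epoxide, C1 and C14 come from dimethyl (R)-malate: anti-selective Fráter–Seebach alkylation makes C1–C2; the C13 ester becomes the epoxide CH2; the C15 ester becomes ketone, then C15=C16H2.
4. The C2–C12 allylic bromide comes from nerol (Z C3=C4), a Z-selective iodo-olefination (C7=C8) and a Negishi coupling with pent-3-ynylzinc iodide (C9–C12 and its methyl).
5. Ring order: only one ring is formed, the 14-membered carbocycle, in step 17.

Key step: step 17

Remark: dimethyl (R)-malate is taken as a purchased material; the oxirane carbon made in step 2 is racemic, which has no consequence because it is excised in step 3.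

**Route**

Step 1
Reactants: 1 nerol
Product: 2 tert-butyl{[(2Z)-3,7-dimethylocta-2,6-dien-1-yl]oxy}diphenylsilane
Conditions: TBDPSCl, imidazole, CH2Cl2, 0 °C → rt
Reagents that add atoms: tert-butyl(chloro)diphenylsilane, CC(C)(C)[Si](Cl)(c1ccccc1)c1ccccc1
Why: Silylation of the primary allylic alcohol gives an ether that should survive peracid, periodic acid, ylide and organozinc conditions.

Step 2
Reactants: 2
Product: 3 tert-butyl{[(2Z)-5-(3,3-dimethyloxiran-2-yl)-3-methylpent-2-en-1-yl]oxy}diphenylsilane (racemic at the oxirane CH)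
Conditions: mCPBA (1.0 equiv), CH2Cl2, −20 → 0 °C
Reagents that add atoms: 3-chloroperbenzoic acid, OOC(=O)c1cccc(Cl)c1
Why: Prilezhaev epoxidation should take place at the more electron-rich terminal trisubstituted alkene, because the other alkene is deactivated inductively by the allylic silyloxy group.

Step 3
Reactants: 3
Product: 4 (4Z)-6-[(tert-butyldiphenylsilyl)oxy]-4-methylhex-4-enal
Conditions: H5IO6, THF/H2O, 0 °C
Reagents that add atoms: none
Why: Periodic acid hydrolyses the epoxide and cleaves the resulting glycol, excising acetone and leaving the aldehyde at C7 with the Z C3=C4 alkene untouched.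

Step 4
Reactants: 4
Product: 5 tert-butyl{[(2Z,6Z)-7-iodo-3-methylocta-2,6-dien-1-yl]oxy}diphenylsilane
Conditions: [Ph3PEt]I, n-BuLi, THF, 0 °C; I2, −78 °C; NaN(SiMe3)2, −20 °C; then 4, −78 °C → rt
Reagents that add atoms: ethyltriphenylphosphonium iodide, CC[P+](c1ccccc1)(c1ccccc1)c1ccccc1.[I-]; iodine, II
Why: Wittig reaction with the α-iodo ylide (Stork–Zhao-type olefination) is kinetically controlled and should place iodine cis to the chain, giving the (Z)-2-iodoalkene that fixes the C7=C8 geometry.

Step 5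
Reactants: 6 pent-3-yn-1-ol
Product: 7 5-iodopent-2-yne
Conditions: I2, PPh3, imidazole, CH2Cl2, 0 °C → rt
Reagents that add atoms: iodine, II
Why: Appel-type iodination converts the primary alcohol into the iodide needed for zinc insertion.

Step 6
Reactants: 7 5-iodopent-2-yne; 5 vinyl iodide
Product: 9 tert-butyl{[(2Z,6Z)-3,7-dimethyldodeca-2,6-dien-10-yn-1-yl]oxy}diphenylsilane, via pent-3-ynylzinc iodide 8 (not isolated)
Conditions: 7, Zn dust, LiCl, THF, 40 °C; then 5, Pd(PPh3)4 (5 mol %), THF, rt
Reagents that add atoms: none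
Why: Negishi coupling of the alkylzinc with the alkenyl iodide proceeds with retention, so the Z-trisubstituted C7=C8 alkene and the methyl-capped alkyne are installed together.

Step 7
Reactants: 9
Product: 10 (2Z,6Z)-3,7-dimethyldodeca-2,6-dien-10-yn-1-ol
Conditions: Bu4NF, THF, 0 °C → rt
Reagents that add atoms: none
Why: Fluoride-mediated desilylation frees the allylic alcohol without touching alkenes or alkyne.

Step 8
Reactants: 10
Product: 11 (2Z,6Z)-1-bromo-3,7-dimethyldodeca-2,6-dien-10-yne
Conditions: CBr4, PPh3, CH2Cl2, −30 → 0 °C; used directly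
Reagents that add atoms: tetrabromomethane, BrC(Br)(Br)Br
Why: Appel bromination at low temperature should give the primary allylic bromide by direct displacement, without allylic transposition or Z/E isomerisation.

Step 9
Reactants: 12 dimethyl (R)-malate (1.5 equiv); 11 allylic bromide
Product: 14 dimethyl (2R,3S)-2-hydroxy-3-[(2Z,6Z)-3,7-dimethyldodeca-2,6-dien-10-yn-1-yl]butanedioate, via dilithium malate alkoxide-enolate 13 (not isolated)
Conditions: LiN(SiMe3)2 (2.1 equiv per 12), THF, −78 → −20 °C; then 11, −78 → −10 °C; aq NH4Cl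
Reagents that add atoms: none
Why: Fráter–Seebach alkylation: the lithium-chelated alkoxide–enolate should be attacked by the allylic bromide on the face opposite the ester-bearing carbinol substituent, setting C1 anti to the C14 hydroxyl, while C14 comes unchanged from the malate.

Step 10
Reactants: 14
Product: 15 methyl (2S,4Z,8Z)-2-[(1R)-1,2-dihydroxyethyl]-5,9-dimethyltetradeca-4,8-dien-12-ynoate
Conditions: BH3·SMe2 (1.05 equiv), NaBH4 (5 mol %), THF, 0 °C → rt; MeOH quench
Reagents that add atoms: none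
Why: Hydroxyl-directed borane reduction: the alkoxyborane formed at the C14 hydroxyl delivers hydride intramolecularly to the neighbouring ester only, so the C13 ester becomes CH2OH and the C15 ester stays.

Step 11
Reactants: 15
Product: 16 methyl (2S,4Z,8Z)-2-[(4R)-2,2-dimethyl-1,3-dioxolan-4-yl]-5,9-dimethyltetradeca-4,8-dien-12-ynoate
Conditions: Me2C(OMe)2, PPTS (cat.), CH2Cl2, rt
Reagents that add atoms: 2,2-dimethoxypropane, COC(C)(C)OC
Why: Acid-catalysed transketalisation protects the 1,2-diol as the five-membered acetonide before the organomagnesium steps.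

Step 12
Reactants: 16
Product: 17 (2S,4Z,8Z)-2-[(4R)-2,2-dimethyl-1,3-dioxolan-4-yl]-N-methoxy-N,5,9-trimethyltetradeca-4,8-dien-12-ynamide
Conditions: MeNH(OMe)·HCl, iPrMgCl, THF, −20 → 0 °C
Reagents that add atoms: N,O-dimethylhydroxylamine hydrochloride, CNOC.Cl
Why: Aminolysis of the methyl ester by the weakly basic chloromagnesium amide gives the Weinreb amide, and C1 should not be enolised under these conditions.

Step 13
Reactants: 18 5-bromo-2-methylpent-2-ene; 17 Weinreb amide
Product: 20 (7S,9Z,13Z)-7-[(4R)-2,2-dimethyl-1,3-dioxolan-4-yl]-2,10,14-trimethylnonadeca-2,9,13-trien-17-yn-6-one, via (4-methylpent-3-enyl)magnesium bromide 19 (not isolated)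
Conditions: 18, Mg, THF, rt → 40 °C; then 17, THF, 0 °C; aq NH4Cl
Reagents that add atoms: none
Why: Weinreb ketone synthesis: the chelated tetrahedral intermediate prevents over-addition and releases the C15 ketone only on work-up.

Step 14
Reactants: 20
Product: 21 (4R)-2,2-dimethyl-4-[(7R,9Z,13Z)-2,10,14-trimethyl-6-methylidenenonadeca-2,9,13-trien-17-yn-7-yl]-1,3-dioxolane
Conditions: Zn, CH2Br2, TiCl4 (pre-formed reagent, THF, 5 °C), then 20, CH2Cl2, 0 °C → rt
Reagents that add atoms: dibromomethane, BrCBr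
Why: Takai–Lombardo methylenation uses a non-basic gem-dimetallic reagent, so the ketone should become C15=C16H2 without epimerisation at C1 or β-elimination of the dioxolane oxygen.

Step 15
Reactants: 21
Product: 22 (2R,3R,5Z,9Z)-6,10-dimethyl-3-(6-methylhepta-1,5-dien-2-yl)pentadeca-5,9-dien-13-yne-1,2-diol
Conditions: AcOH/THF/H2O (3:1:1), 40 °C
Reagents that add atoms: none
Why: Mild acid hydrolysis of the acetonide frees the 1,2-diol under conditions that should leave the alkenes and alkyne alone.

Step 16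
Reactants: 22
Product: 24 (2R)-2-[(7R,9Z,13Z)-2,10,14-trimethyl-6-methylidenenonadeca-2,9,13-trien-17-yn-7-yl]oxirane, via primary triisopropylbenzenesulfonate 23 (not isolated)
Conditions: NaH (2.5 equiv), 1-(2,4,6-triisopropylbenzenesulfonyl)imidazole, THF, 0 °C → rt
Reagents that add atoms: none
Why: The bulky sulfonylimidazole should sulfonylate the primary alkoxide selectively, and intramolecular Williamson closure by the C14 alkoxide then gives the terminal epoxide with retention at C14, because its C–O bond is not broken.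

Step 17
Reactants: 24
Product: 25 (1S,3E,7Z,11Z,14R)-3,7,11-trimethyl-14-(6-methylhepta-1,5-dien-2-yl)cyclotetradeca-3,7,11-trien-1-ol
Conditions: Ni(cod)2 (20 mol %), PBu3 (40 mol %), Et3B (4 equiv), THF, 0.005 M (24 added by syringe pump), 25 → 40 °C; aq NH4Cl
Reagents that add atoms: none
Why: Proposed new method: PBu3-ligated zerovalent nickel binds the C11≡C12 alkyne and, with the epoxide activated by Et3B, couples C12 oxidatively with the unsubstituted epoxide carbon C13 to a six-membered oxanickelacycle (nickel on C11 and on the C14 oxygen), which is opened by ethyl transfer from boron, β-hydride elimination (loss of ethene) and C11–H reductive elimination, so that C13 and H add cis across the alkyne. The closest known reaction type is the Ni(cod)2/PBu3/Et3B reductive coupling of alkynes with monosubstituted epoxides, known intermolecularly, in small-ring closures and for closing a 14-membered macrolide ring; new here is a methyl-capped dialkyl alkyne closing an all-carbon ring. The 14-membered ring is closed in the endo mode at both partners (both alkyne carbons and both epoxide carbons become ring atoms), under high dilution. No stereocentre is created: C14 keeps the epoxide configuration because its C–O bond is never broken (the descriptor changes from R to S only through the priority change), C1 is a spectator, and the E geometry of C11=C12 follows from the cis addition. The step needs C–C bond formation at the methyl-bearing alkyne carbon and at the epoxide CH2; the epoxide site is secured by its unsubstituted terminus, the alkyne site by the smaller methyl group at the bond-forming carbon (the long chain sits next to nickel) and by the preference for a 14-membered ring with an endocyclic E alkene over a 13-membered ring with an exocyclic ethylidene. The trisubstituted and 1,1-disubstituted alkenes should bind zerovalent nickel too weakly to compete.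

Step 18
Reactants: 25
Product: 26 (1E,5Z,9Z,12R,13S)-13-methoxy-1,5,9-trimethyl-12-(6-methylhepta-1,5-dien-2-yl)cyclotetradeca-1,5,9-triene (target)
Conditions: NaH, MeI, THF/DMF, 0 °C → rt
Reagents that add atoms: iodomethane, CI
Why: Williamson etherification of the secondary alkoxide installs the methyl ether without touching either stereocentre.

**Compound list**

1 | nerol, (2Z)-3,7-dimethylocta-2,6-dien-1-ol | CC(C)=CCC/C(C)=C\CO | starting material
2 | tert-butyl{[(2Z)-3,7-dimethylocta-2,6-dien-1-yl]oxy}diphenylsilane | CC(C)=CCC/C(C)=C\CO[Si](c1ccccc1)(c1ccccc1)C(C)(C)C | intermediate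
3 | tert-butyl{[(2Z)-5-(3,3-dimethyloxiran-2-yl)-3-methylpent-2-en-1-yl]oxy}diphenylsilane (racemic oxirane CH) | CC1(C)OC1CC/C(C)=C\CO[Si](c1ccccc1)(c1ccccc1)C(C)(C)C | intermediate
4 | (4Z)-6-[(tert-butyldiphenylsilyl)oxy]-4-methylhex-4-enal | O=CCC/C(C)=C\CO[Si](c1ccccc1)(c1ccccc1)C(C)(C)C | intermediate
5 | tert-butyl{[(2Z,6Z)-7-iodo-3-methylocta-2,6-dien-1-yl]oxy}diphenylsilane | I/C(C)=C\CC/C(C)=C\CO[Si](c1ccccc1)(c1ccccc1)C(C)(C)C | intermediate
6 | pent-3-yn-1-ol | CC#CCCO | starting material
7 | 5-iodopent-2-yne | CC#CCCI | intermediate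
8 | pent-3-ynylzinc iodide | CC#CCC[Zn]I | intermediate (not isolated)
9 | tert-butyl{[(2Z,6Z)-3,7-dimethyldodeca-2,6-dien-10-yn-1-yl]oxy}diphenylsilane | CC#CCC/C(C)=C\CC/C(C)=C\CO[Si](c1ccccc1)(c1ccccc1)C(C)(C)C | intermediate
10 | (2Z,6Z)-3,7-dimethyldodeca-2,6-dien-10-yn-1-ol | CC#CCC/C(C)=C\CC/C(C)=C\CO | intermediate
11 | (2Z,6Z)-1-bromo-3,7-dimethyldodeca-2,6-dien-10-yne | CC#CCC/C(C)=C\CC/C(C)=C\CBr | intermediate
12 | dimethyl (R)-malate, dimethyl (2R)-2-hydroxybutanedioate | COC(=O)C[C@@H](O)C(=O)OC | starting material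
13 | dilithium alkoxide–enolate of dimethyl (R)-malate (chelated, enolate oxygen cis to the carbinol carbon) | COC(=O)[C@H]([O-])/C=C(\[O-])OC.[Li+].[Li+] | intermediate (not isolated)
14 | dimethyl (2R,3S)-2-hydroxy-3-[(2Z,6Z)-3,7-dimethyldodeca-2,6-dien-10-yn-1-yl]butanedioate | COC(=O)[C@H](O)[C@H](C/C=C(/C)CC/C=C(/C)CCC#CC)C(=O)OC | intermediate
15 | methyl (2S,4Z,8Z)-2-[(1R)-1,2-dihydroxyethyl]-5,9-dimethyltetradeca-4,8-dien-12-ynoate | OC[C@H](O)[C@H](C/C=C(/C)CC/C=C(/C)CCC#CC)C(=O)OC | intermediate
16 | methyl (2S,4Z,8Z)-2-[(4R)-2,2-dimethyl-1,3-dioxolan-4-yl]-5,9-dimethyltetradeca-4,8-dien-12-ynoate | CC1(C)OC[C@H](O1)[C@H](C/C=C(/C)CC/C=C(/C)CCC#CC)C(=O)OC | intermediate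
17 | (2S,4Z,8Z)-2-[(4R)-2,2-dimethyl-1,3-dioxolan-4-yl]-N-methoxy-N,5,9-trimethyltetradeca-4,8-dien-12-ynamide | CC1(C)OC[C@H](O1)[C@H](C/C=C(/C)CC/C=C(/C)CCC#CC)C(=O)N(C)OC | intermediate
18 | 5-bromo-2-methylpent-2-ene | CC(C)=CCCBr | starting material
19 | (4-methylpent-3-enyl)magnesium bromide | CC(C)=CCC[Mg]Br | intermediate (not isolated)
20 | (7S,9Z,13Z)-7-[(4R)-2,2-dimethyl-1,3-dioxolan-4-yl]-2,10,14-trimethylnonadeca-2,9,13-trien-17-yn-6-one | CC1(C)OC[C@H](O1)[C@H](C/C=C(/C)CC/C=C(/C)CCC#CC)C(=O)CCC=C(C)C | intermediate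
21 | (4R)-2,2-dimethyl-4-[(7R,9Z,13Z)-2,10,14-trimethyl-6-methylidenenonadeca-2,9,13-trien-17-yn-7-yl]-1,3-dioxolane | CC1(C)OC[C@H](O1)[C@H](C/C=C(/C)CC/C=C(/C)CCC#CC)C(=C)CCC=C(C)C | intermediate
22 | (2R,3R,5Z,9Z)-6,10-dimethyl-3-(6-methylhepta-1,5-dien-2-yl)pentadeca-5,9-dien-13-yne-1,2-diol | OC[C@H](O)[C@H](C/C=C(/C)CC/C=C(/C)CCC#CC)C(=C)CCC=C(C)C | intermediate
23 | primary 2,4,6-triisopropylbenzenesulfonate of diol 22 | CC(C)c1cc(C(C)C)c(S(=O)(=O)OC[C@H](O)[C@H](C/C=C(/C)CC/C=C(/C)CCC#CC)C(=C)CCC=C(C)C)c(C(C)C)c1 | intermediate (not isolated)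
24 | (2R)-2-[(7R,9Z,13Z)-2,10,14-trimethyl-6-methylidenenonadeca-2,9,13-trien-17-yn-7-yl]oxirane | O1C[C@H]1[C@H](C/C=C(/C)CC/C=C(/C)CCC#CC)C(=C)CCC=C(C)C | intermediate
25 | (1S,3E,7Z,11Z,14R)-3,7,11-trimethyl-14-(6-methylhepta-1,5-dien-2-yl)cyclotetradeca-3,7,11-trien-1-ol | C=C(CCC=C(C)C)[C@H]1C/C=C(/C)CC/C=C(/C)CC/C=C(\C)C[C@@H]1O | intermediate
26 | (1E,5Z,9Z,12R,13S)-13-methoxy-1,5,9-trimethyl-12-(6-methylhepta-1,5-dien-2-yl)cyclotetradeca-1,5,9-triene | C=C(CCC=C(C)C)[C@H]1C/C=C(/C)CC/C=C(/C)CC/C=C(\C)C[C@@H]1OC | target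

**Step count and risks**

Total step count: 18. Longest linear sequence: 17 steps (steps 1–4 and 6–18, from nerol).

The three steps most likely to fail:

1. Step 17 (Proposed new method). What may go wrong: alkyne insertion with the opposite regiochemistry (bond formation at C11, leading to a 13-membered ring with an exocyclic ethylidene), intermolecular coupling and oligomerisation, or isomerisation of the epoxide before it couples. The fallback uses known chemistry, sets out from epoxide 24 and comes back at alcohol 25. BF3·OEt2-promoted opening of the epoxide at its CH2 end with 1-propynyllithium (THF, −78 °C) should give the homopropargylic diynol F1, so the C12–C13 bond is made intermolecularly. Ring-closing alkyne metathesis (Mo(≡CC6H4-4-OMe)(OSiPh3)3, 5 Å molecular sieves, toluene, high dilution, 80 °C) then closes the 14-membered ring between C11 and C12 with loss of but-2-yne, giving the cycloalkynol F2; the hindered secondary hydroxyl is expected to be tolerated. Hydroxyl-directed trans-hydrostannation ([Cp*RuCl]4, Bu3SnH, CH2Cl2, rt) should place tin on C12, the alkyne carbon nearer the hydroxyl, and hydrogen on C11 from the opposite face, giving the alkenylstannane F3. Stille methylation with retention (Pd(PPh3)4, copper thiophene-2-carboxylate Cu(O2C-C4H3S), [Bu4N][Ph2PO2], MeI, DMF) returns 25 with the E C11=C12 alkene.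

2. Step 4. What may go wrong: decomposition of the α-iodo ylide before it meets the aldehyde (loss of iodine, giving non-iodinated alkene) and erosion of the Z/E selectivity. The fallback sets out from aldehyde 4 and comes back at alcohol 10. Still–Gennari olefination with methyl 2-[bis(2,2,2-trifluoroethoxy)phosphoryl]propanoate (KN(SiMe3)2, 18-crown-6, THF, −78 °C) should give the (Z)-enoate F4. Reduction with i-Bu2AlH (CH2Cl2, −78 °C) gives the allylic alcohol F5, and CBr4/PPh3 gives the allylic bromide F6. Displacement with the lithium derivative of 1-(trimethylsilyl)propyne (n-BuLi, THF, −78 °C) gives the silylated enyne F7. Bu4NF removes both silyl groups to give the terminal alkynol F8, whose dianion (n-BuLi, 2 equiv, THF) is methylated on carbon with MeI to give 10.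

3. Step 10. What may go wrong: competing hydroboration of the trisubstituted alkenes or the alkyne by borane, or reduction of the second ester. The fallback sets out from hydroxy diester 14 and comes back at ketone 20. LiAlH4 (THF, 0 °C) reduces both esters to the triol F9. 2,2-Dimethoxypropane/PPTS should form the five-membered acetonide of the 1,2-diol selectively, leaving the primary alcohol F10. Dess–Martin periodinane gives the aldehyde F11, Grignard reagent 19 adds to give the secondary alcohol F12 (epimers at the new carbinol, without consequence), and a second Dess–Martin oxidation gives 20.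

**Further compounds**

F1 | step 17 | (5S,6R,8Z,12Z)-9,13-dimethyl-6-(6-methylhepta-1,5-dien-2-yl)octadeca-8,12-dien-2,16-diyn-5-ol | CC#CC[C@H](O)[C@H](C/C=C(/C)CC/C=C(/C)CCC#CC)C(=C)CCC=C(C)C
F2 | step 17 | (1S,7Z,11Z,14R)-7,11-dimethyl-14-(6-methylhepta-1,5-dien-2-yl)cyclotetradeca-7,11-dien-3-yn-1-ol | C=C(CCC=C(C)C)[C@H]1C/C=C(/C)CC/C=C(/C)CCC#CC[C@@H]1O
F3 | step 17 | (1S,3Z,7Z,11Z,14R)-7,11-dimethyl-14-(6-methylhepta-1,5-dien-2-yl)-3-(tributylstannyl)cyclotetradeca-3,7,11-trien-1-ol | C=C(CCC=C(C)C)[C@H]1C/C=C(/C)CC/C=C(/C)CC/C=C(\[Sn](CCCC)(CCCC)CCCC)C[C@@H]1O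
F4 | step 4 | methyl (2Z,6Z)-8-[(tert-butyldiphenylsilyl)oxy]-2,6-dimethylocta-2,6-dienoate | COC(=O)/C(C)=C\CC/C(C)=C\CO[Si](c1ccccc1)(c1ccccc1)C(C)(C)C
F5 | step 4 | (2Z,6Z)-8-[(tert-butyldiphenylsilyl)oxy]-2,6-dimethylocta-2,6-dien-1-ol | OC/C(C)=C\CC/C(C)=C\CO[Si](c1ccccc1)(c1ccccc1)C(C)(C)C
F6 | step 4 | {[(2Z,6Z)-8-bromo-3,7-dimethylocta-2,6-dien-1-yl]oxy}(tert-butyl)diphenylsilane | BrC/C(C)=C\CC/C(C)=C\CO[Si](c1ccccc1)(c1ccccc1)C(C)(C)C
F7 | step 4 | tert-butyl{[(2Z,6Z)-3,7-dimethyl-11-(trimethylsilyl)undeca-2,6-dien-10-yn-1-yl]oxy}diphenylsilane | C[Si](C)(C)C#CCC/C(C)=C\CC/C(C)=C\CO[Si](c1ccccc1)(c1ccccc1)C(C)(C)C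
F8 | step 4 | (2Z,6Z)-3,7-dimethylundeca-2,6-dien-10-yn-1-ol | C#CCC/C(C)=C\CC/C(C)=C\CO
F9 | step 10 | (2R,3R)-3-[(2Z,6Z)-3,7-dimethyldodeca-2,6-dien-10-yn-1-yl]butane-1,2,4-triol | OC[C@H](O)[C@H](C/C=C(/C)CC/C=C(/C)CCC#CC)CO
F10 | step 10 | (2R,4Z,8Z)-2-[(4R)-2,2-dimethyl-1,3-dioxolan-4-yl]-5,9-dimethyltetradeca-4,8-dien-12-yn-1-ol | CC1(C)OC[C@H](O1)[C@H](C/C=C(/C)CC/C=C(/C)CCC#CC)CO
F11 | step 10 | (2S,4Z,8Z)-2-[(4R)-2,2-dimethyl-1,3-dioxolan-4-yl]-5,9-dimethyltetradeca-4,8-dien-12-ynal | CC1(C)OC[C@H](O1)[C@H](C/C=C(/C)CC/C=C(/C)CCC#CC)C=O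
F12 | step 10 | (7R,9Z,13Z)-7-[(4R)-2,2-dimethyl-1,3-dioxolan-4-yl]-2,10,14-trimethylnonadeca-2,9,13-trien-17-yn-6-ol (both C6 epimers) | CC1(C)OC[C@H](O1)[C@H](C/C=C(/C)CC/C=C(/C)CCC#CC)C(O)CCC=C(C)C
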